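## Retrosynthetic overview
1. The target comes from O-methylation of the free C8 phenol, (2S)-7-methoxy-2-(3,4,5-trimethoxyphenyl)chroman-8-ol.
2. That phenol comes from an (S)-ethynyl ether carrying a 2-(5-methoxyfuran-2-yl)ethyl arm. One gold-catalysed furan–yne cycloisomerisation makes C8a–C4a (ring C) and then C8–C7 (ring A). The furan oxygen ends as O8 and the furan OMe as 7-OMe.
3. The ethynyl ether comes from the (S)-carbinol plus trichloroethylene, which supplies C8a and C8. The C2–O1 bond is never broken.
4. The (S)-carbinol comes from the furyl enone by tandem C=C/C=O asymmetric transfer hydrogenation, which sets C2.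
5. The enone comes from 3,4,5-trimethoxyacetophenone, 5-bromofurfural and NaOMe. Ring order: ring B is bought, then ring C and ring A form in the same flask, C before A.

Assumption: flavan numbering (O1, C2–C4, C4a, C5–C8, C8a) is used for these atoms throughout, including in open-chain precursors, and 1 and 2 are taken as catalogue chemicals.

## Route

Step 1
Reactants: 1 5-bromofuran-2-carbaldehyde (5-bromofurfural); 2 1-(3,4,5-trimethoxyphenyl)ethan-1-one (3,4,5-trimethoxyacetophenone)
Product: 4 (E)-3-(5-methoxyfuran-2-yl)-1-(3,4,5-trimethoxyphenyl)prop-2-en-1-one, via 5-methoxyfurfural 3 (not isolated)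
Conditions: 1, NaOMe (2.5 equiv), MeOH, reflux, 3 h; then 2, rt, 16 h
Reagents that add atoms: sodium methoxide, [Na+].[O-]C
Why: Methoxide replaces the formyl-activated 5-bromide by nucleophilic aromatic substitution (addition–elimination), and the same base then drives a Claisen–Schmidt aldol condensation whose E1cB dehydration gives the (E)-enone; no stereocentre is formed.

Step 2
Reactants: 4 (E)-3-(5-methoxyfuran-2-yl)-1-(3,4,5-trimethoxyphenyl)prop-2-en-1-one
Product: 6 (S)-3-(5-methoxyfuran-2-yl)-1-(3,4,5-trimethoxyphenyl)propan-1-ol, via saturated ketone 5 (not isolated)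
Conditions: RuCl(p-cymene)[(S,S)-TsDPEN] (2 mol %), HCO2Na (10 equiv), H2O/MeOH 1:1, 40 °C
Reagents that add atoms: none
Why: In this Noyori–Ikariya asymmetric transfer hydrogenation the ruthenium hydride first reduces the polarised C=C by 1,4-addition and then reduces the aryl ketone through the six-membered Ru–H/N–H transition state with its CH/π contact to ring B, so the (S,S)-ligand gives the (S)-carbinol (future C2), while the weakly basic medium spares the acid-labile methoxyfuran.

Step 3
Reactants: 6 (S)-3-(5-methoxyfuran-2-yl)-1-(3,4,5-trimethoxyphenyl)propan-1-ol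
Product: 10 (S)-2-[3-(ethynyloxy)-3-(3,4,5-trimethoxyphenyl)propyl]-5-methoxyfuran, via dichlorovinyl ether 7 (not isolated), via chloroalkynyl ether 8 (not isolated), via lithium alkynyl ether 9 (not isolated)
Conditions: KH (1.3 equiv), THF, 0 °C; Cl2C=CHCl (1.1 equiv), −50 °C to rt; n-BuLi (2.3 equiv), −78 to −40 °C; H2O, −78 °C; fast filtration through basic alumina, kept below 0 °C
Reagents that add atoms: trichloroethylene, ClC=C(Cl)Cl
Why: In this Greene-type alkynyl ether synthesis, deprotonated 6 adds anti to dichloroacetylene made from trichloroethylene, n-BuLi then eliminates HCl and exchanges chlorine for lithium, and protonation gives the terminal alkynyl ether; every reagent is basic and the carbinol C–O bond is untouched, so (S) is retained.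

Step 4
Reactants: 10 (S)-2-[3-(ethynyloxy)-3-(3,4,5-trimethoxyphenyl)propyl]-5-methoxyfuran
Product: 13 (2S)-7-methoxy-2-(3,4,5-trimethoxyphenyl)chroman-8-ol, via pyrano-oxepine 11 (not isolated), via arene oxide 12 (not isolated)
Conditions: Au(NTf2)(PPh3) (3 mol %), 4 Å MS, CH2Cl2, −20 °C to rt
Reagents that add atoms: none
Why: Proposed new method: monovalent gold polarises the alkynyl ether like a ketene oxonium ion, so the O1-bearing carbon is attacked 6-exo-dig by the alkyl-bearing furan carbon (the most nucleophilic site, conjugated to OMe), which closes ring C; the furan then opens to a (Z)-enoate/vinyl gold carbene, the ester carbonyl oxygen adds to the carbene CH to give oxepine 11, 6π closure gives arene oxide 12 (ring A), and epoxide opening, assisted by both the 7-OMe and O1, leaves the oxygen on the former alkyne CH as 8-OH; the closest known reaction type is the Hashmi gold-catalysed furan–yne phenol synthesis, which turns tethered alkynyl ethers into chroman-8-ols, the new element being the 5-methoxy group on the furan; C2 is a spectator and stays (S).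

Step 5
Reactants: 13 (2S)-7-methoxy-2-(3,4,5-trimethoxyphenyl)chroman-8-ol
Product: 14 (2S)-7,8,3',4',5'-pentamethoxyflavan
Conditions: MeI (2 equiv), K2CO3 (2 equiv), acetone, 40 °C
Reagents that add atoms: iodomethane, CI
Why: This Williamson ether synthesis (SN2 of the phenoxide on MeI) caps the only free OH under mild base, which cannot touch the C2 benzylic ether stereocentre.

## Compound list
1 | 5-bromofuran-2-carbaldehyde | O=Cc1ccc(Br)o1 | starting material
2 | 1-(3,4,5-trimethoxyphenyl)ethan-1-one | CC(=O)c1cc(OC)c(OC)c(OC)c1 | starting material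
3 | 5-methoxyfuran-2-carbaldehyde | COc1ccc(C=O)o1 | intermediate
4 | (E)-3-(5-methoxyfuran-2-yl)-1-(3,4,5-trimethoxyphenyl)prop-2-en-1-one | COc1ccc(/C=C/C(=O)c2cc(OC)c(OC)c(OC)c2)o1 | intermediate
5 | 3-(5-methoxyfuran-2-yl)-1-(3,4,5-trimethoxyphenyl)propan-1-one | COc1ccc(CCC(=O)c2cc(OC)c(OC)c(OC)c2)o1 | intermediate
6 | (S)-3-(5-methoxyfuran-2-yl)-1-(3,4,5-trimethoxyphenyl)propan-1-ol | COc1cc([C@@H](O)CCc2ccc(OC)o2)cc(OC)c1OC | intermediate
7 | (S)-2-{3-[(E)-1,2-dichlorovinyloxy]-3-(3,4,5-trimethoxyphenyl)propyl}-5-methoxyfuran | COc1cc([C@@H](O/C(Cl)=C\Cl)CCc2ccc(OC)o2)cc(OC)c1OC | intermediate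
8 | (S)-2-[3-(chloroethynyloxy)-3-(3,4,5-trimethoxyphenyl)propyl]-5-methoxyfuran | COc1cc([C@@H](OC#CCl)CCc2ccc(OC)o2)cc(OC)c1OC | intermediate
9 | lithium acetylide of 10 (Li on the terminal alkyne carbon, S) | COc1cc([C@@H](OC#C[Li])CCc2ccc(OC)o2)cc(OC)c1OC | intermediate
10 | (S)-2-[3-(ethynyloxy)-3-(3,4,5-trimethoxyphenyl)propyl]-5-methoxyfuran | COc1cc([C@@H](OC#C)CCc2ccc(OC)o2)cc(OC)c1OC | intermediate
11 | (2S)-7-methoxy-2-(3,4,5-trimethoxyphenyl)-3,4-dihydro-2H-pyrano[2,3-c]oxepine | COC1=CC=C2CC[C@@H](c3cc(OC)c(OC)c(OC)c3)OC2=CO1 | intermediate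
12 | (2S)-7,8-epoxy-7-methoxy-2-(3,4,5-trimethoxyphenyl)-3,4,7,8-tetrahydro-2H-chromene (arene oxide, epoxide face not controlled) | COC12C=CC3=C(O[C@H](c4cc(OC)c(OC)c(OC)c4)CC3)C1O2 | intermediate
13 | (2S)-7-methoxy-2-(3,4,5-trimethoxyphenyl)chroman-8-ol | COc1cc([C@@H]2CCc3ccc(OC)c(O)c3O2)cc(OC)c1OC | intermediate
14 | (2S)-7,8,3',4',5'-pentamethoxyflavan | COc1cc([C@@H]2CCc3ccc(OC)c(OC)c3O2)cc(OC)c1OC | target

## Step count
- Total step count: 5.
- Longest linear sequence: 5 (from 1 or 2 to 14).

## The three steps most likely to fail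

**Step 4 (highest risk).** There are three weak points.
- The carbonyl released from a methoxyfuran is an ester carbonyl. It is a weaker nucleophile toward the gold carbene than the aldehyde or ketone carbonyl of the known cases.
- The gold-activated alkynyl ether can ionise at the benzylic C2–O1 bond.
- The electron-rich ring B can compete as the nucleophile.

The fallback takes the C7 oxygen out of the cyclisation substrate and adds it after the two rings are made. The ring construction then runs on the precedented parent furan. It sets out from 2 and comes back at 14.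

Condensing 2 with furfural (NaOH, EtOH) gives the furyl enone F1. Reduction as in step 2 passes through the saturated furyl ketone F2 to the (S)-furyl carbinol F3. The sequence of step 3 then leads through the dichlorovinyl ether F4, the chloroalkynyl ether F5 and the lithium alkynyl ether F6 to the ethynyl ether F7. The catalyst of step 4 converts F7 through the parent pyrano-oxepine F8 and the parent arene oxide F9 into the chroman-8-ol F10.

Ortho-selective formylation (MgCl2, Et3N, paraformaldehyde, MeCN, reflux) can only hit C7 and gives the salicylaldehyde F11. Dakin oxidation (H2O2, NaOH, THF/H2O, 0 °C) passes through the aryl formate F12 to the chroman-7,8-diol F13. Double methylation (excess MeI, K2CO3, acetone, under argon) delivers 14.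

**Step 3.** The secondary benzylic ethynyl ether is thermally fragile. It can undergo retro-ene loss of ketene or a [3,3] shift into ring B. The dichloroacetylene/KH chemistry may also be unclean on this substrate.

The fallback builds the two alkyne carbons one at a time from a formate, without KH and without dichloroacetylene. It sets out from 6 and comes back at 8, and from there to 9 and 10. Formylation of 6 with acetic formic anhydride and pyridine (0 °C) gives the carbinyl formate F14. Wittig-type dichloromethylenation of the formate carbonyl (PPh3, CCl4, THF, 60 °C) gives the 2,2-dichlorovinyl ether F15. n-BuLi at −78 °C eliminates HCl from F15 to give 8, which continues as in step 3.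

**Step 2.** The donor furan deactivates the enone β-carbon. 1,2-Reduction may therefore outrun 1,4-reduction and leave an ionisation-prone allylic alcohol.

The fallback splits the two reductions between two unrelated mechanisms. It sets out from 4 and comes back at 6. The C=C bond is hydrogenated heterogeneously (H2 1 atm, Pd/C poisoned with Ph2S, EtOAc) and 5 is isolated. The aryl alkyl ketone is then reduced with BH3·SMe2 and (R)-2-methyl-CBS-oxazaborolidine (10 mol %, THF, −20 °C), which gives the (S)-carbinol 6.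

## Further compounds
F1 | step 4 | (E)-3-(furan-2-yl)-1-(3,4,5-trimethoxyphenyl)prop-2-en-1-one | O=C(/C=C/c1ccco1)c1cc(OC)c(OC)c(OC)c1
F2 | step 4 | 3-(furan-2-yl)-1-(3,4,5-trimethoxyphenyl)propan-1-one | O=C(CCc1ccco1)c1cc(OC)c(OC)c(OC)c1
F3 | step 4 | (S)-3-(furan-2-yl)-1-(3,4,5-trimethoxyphenyl)propan-1-ol | COc1cc([C@@H](O)CCc2ccco2)cc(OC)c1OC
F4 | step 4 | (S)-2-{3-[(E)-1,2-dichlorovinyloxy]-3-(3,4,5-trimethoxyphenyl)propyl}furan | COc1cc([C@@H](O/C(Cl)=C\Cl)CCc2ccco2)cc(OC)c1OC
F5 | step 4 | (S)-2-[3-(chloroethynyloxy)-3-(3,4,5-trimethoxyphenyl)propyl]furan | COc1cc([C@@H](OC#CCl)CCc2ccco2)cc(OC)c1OC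
F6 | step 4 | lithium acetylide of F7 | COc1cc([C@@H](OC#C[Li])CCc2ccco2)cc(OC)c1OC
F7 | step 4 | (S)-2-[3-(ethynyloxy)-3-(3,4,5-trimethoxyphenyl)propyl]furan | COc1cc([C@@H](OC#C)CCc2ccco2)cc(OC)c1OC
F8 | step 4 | (2S)-2-(3,4,5-trimethoxyphenyl)-3,4-dihydro-2H-pyrano[2,3-c]oxepine | C1=CC=C2CC[C@@H](c3cc(OC)c(OC)c(OC)c3)OC2=CO1
F9 | step 4 | (2S)-7,8-epoxy-2-(3,4,5-trimethoxyphenyl)-3,4,7,8-tetrahydro-2H-chromene | C12C=CC3=C(O[C@H](c4cc(OC)c(OC)c(OC)c4)CC3)C1O2
F10 | step 4 | (2S)-2-(3,4,5-trimethoxyphenyl)chroman-8-ol | COc1cc([C@@H]2CCc3cccc(O)c3O2)cc(OC)c1OC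
F11 | step 4 | (2S)-8-hydroxy-2-(3,4,5-trimethoxyphenyl)chroman-7-carbaldehyde | COc1cc([C@@H]2CCc3ccc(C=O)c(O)c3O2)cc(OC)c1OC
F12 | step 4 | (2S)-8-hydroxy-2-(3,4,5-trimethoxyphenyl)chroman-7-yl formate | COc1cc([C@@H]2CCc3ccc(OC=O)c(O)c3O2)cc(OC)c1OC
F13 | step 4 | (2S)-2-(3,4,5-trimethoxyphenyl)chroman-7,8-diol | COc1cc([C@@H]2CCc3ccc(O)c(O)c3O2)cc(OC)c1OC
F14 | step 3 | (S)-3-(5-methoxyfuran-2-yl)-1-(3,4,5-trimethoxyphenyl)propyl formate | COc1cc([C@@H](OC=O)CCc2ccc(OC)o2)cc(OC)c1OC
F15 | step 3 | (S)-2-[3-(2,2-dichlorovinyloxy)-3-(3,4,5-trimethoxyphenyl)propyl]-5-methoxyfuran | COc1cc([C@@H](OC=C(Cl)Cl)CCc2ccc(OC)o2)cc(OC)c1OC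
F0 | step 2 | none | none
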